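# Synthesis plan for CNP0315707.1: (1R,4R,5S,6S,8R,9S)-8,9-epoxy-6-hydroxydaucan-4-yl 4-hydroxy-3-methoxybenzoate (21)

Daucane numbering is used for all bicyclic compounds. Ring A is C1–C5 and ring B is C1, C5–C10. C1 carries methyl C15, C4 carries the isopropyl group and an oxygen, C6 carries an oxygen, and C8 carries methyl C14. The β face is that of the C1 methyl group; the α face is that of H5.

## The problem

Target 21 is a trans-fused bicyclo[5.3.0]decane in which cyclopentane ring A and cycloheptane ring B share the C1–C5 bond, C1 is a methylated quaternary carbon and H5 lies on the opposite (α) face. It has six stereocentres: C1 (R), the fully substituted C4 (R, ester oxygen β, isopropyl α), C5 (S), the carbinol C6 (S, hydroxyl α) and the α-epoxide at C8/C9 (8R,9S). A C6 oxygen introduced first can govern the others: it biases the face on which a chain attached to C6 reaches C1, it makes the trans ring fusion the favoured C5 epimer while C4 is a ketone, together with the C1 methyl group it steers a nucleophile to the α face of C4, and as the free hydroxyl it delivers an oxidant to the α face of C8=C9. The hard bond is the ester, which sits on the more hindered of two hydroxyls and is 1,3 to the other, so C6 must be masked during acylation and no alkoxide may form at C6 afterwards or the acyl group can migrate. The trisubstituted epoxide will not tolerate Lewis or protic acid, the phenol needs protection from oxidants and strong base, and any β-oxygenated C4 ketone can lose its C6 oxygen by E1cB elimination. The enabling feature is that C4, C5 and C1 map onto the carbonyl, α- and β-carbons of 3-methylcyclopent-2-enone, with C6 on the α-carbon. C10–C9=C8(CH3) of ring B is an allyl unit whose terminus C10 is bonded to C1. With silicon on C8 it becomes an allylsilane that can add to C1, close ring B, create the quaternary carbon and leave the alkene at C8=C9, where the epoxide is needed.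

## Retrosynthesis

**Epoxide and phenol (21 ⇒ 20 ⇒ 19).** The two C–O bonds of the epoxide are cut last, after removal of a phenol protecting group. An epoxide installed earlier would not survive the Lewis acid and organometallic steps. Its α configuration is what the 6α-hydroxyl of homoallylic alcohol 19 delivers, whereas an undirected peracid would depend on sterics alone. Precursor 19 has two fewer stereocentres. The forward reaction must oxidise only the ring alkene and leave the ester and the allyl ether alone; the final unmasking of 20 must be neutral.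

**Ester (19 ⇒ 18 ⇒ 12 + 16).** The acyl C–O bond is cut to tertiary alcohol 12 and acid chloride 16, which comes from vanillic acid 13 through acid 15. Acylating a 4,6-diol would go to C6, so the C6 silyl ether is kept until the ester is in place (18). An allyl ether protects the phenol because it survives alkoxide, HF and the vanadium oxidation and is removed without acid or base. The forward step is O-acylation of a very hindered tertiary alkoxide.

**Isopropyl group (12 ⇒ 11).** The C4–C11 bond is cut to ketone 11. Carrying the isopropyl carbinol through ring construction would remove the carbonyl that activates C1 and makes C5 correctable. The precursor loses three carbons and one stereocentre. The forward reaction must add, not enolise or reduce, and must come from the α face.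

**Ring B (11 ⇒ 9).** The C1–C10 bond is cut. Cutting C8=C9 (metathesis) would leave the quaternary carbon to an intermolecular addition to a tetrasubstituted enone. Cutting C5–C6 (aldol) would close a seven-membered ring with no handle on C1. The C1–C10 cut lets the ring closure itself build the quaternary carbon, intramolecularly and under control of C6. Precursor 9 is monocyclic with one stereocentre that matters. The forward reaction must bond through C10 and not C8, add 1,4 and not 1,2, choose the right face of the enone, and end with the trans ring fusion.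

**Side chain to enone (9 ⇒ 8 ⇒ 6 + 7).** The C5–C6 bond is cut to aldehyde 6 and commercial bromoenone 7. A Morita–Baylis–Hillman reaction fails on β-substituted enones, and aldol condensation gives the wrong oxidation pattern. A Nozaki–Hiyama–Kishi coupling uses 7 directly and lets a chiral ligand on chromium set C6. The forward step must add to the aldehyde and not the ketone and must be enantioselective; silylation then gives 9.

**Allylsilane (6 ⇒ 5 ⇒ 2 + 3; 2 ⇒ 1).** The C7–C8 bond is cut by a [3,3] shift. Johnson–Claisen rearrangement of vinylsilane 2 with orthoester 3 places silicon, methyl and vinyl on one carbon in ester 5, whereas alkylating a silylallyl anion would give α/γ mixtures. Vinylsilane 2 comes from but-2-yn-1-ol 1 by hydrosilylation. The forward steps need silicon on the alkyne carbon remote from the hydroxyl and a rearrangement that forms a quaternary carbon.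

## Roads not taken

**Alternative 1:** The cut is C1–C2 and C4–C5: ring A is annulated onto a preformed seven-membered ring, 3,6-dimethylcyclohepta-2,5-dien-1-one A1, using 1-(propan-2-yl)cyclopropan-1-ol A2. In the forward step Et2Zn opens A2 to the zinc homoenolate ethyl(4-methyl-3-oxopentyl)zinc A3. A chiral phosphoramidite complex of CuOTf transfers the oxoalkyl group of A3 to C1 of A1, and ring A closes by aldol addition of C5 to the isopropyl ketone, giving 4-hydroxydauc-8-en-6-one A4.
- Merits: two small pieces give the whole skeleton, the quaternary carbon, the isopropyl carbinol and C5 in one operation, with no protecting group.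
- Weak points:
  - Enantioselective transfer of a weakly nucleophilic homoenolate such as A3 to a β,β-disubstituted cycloheptenone has little to lean on.
  - The skipped C8=C9 alkene of A1 is β,γ to the ketone and can slip into conjugation.
  - Aldol closure onto a hindered ketone is reversible. The tertiary alkoxide of A4, which must be acylated, can reopen ring A by retro-aldol.
  - C6 would still have to be set by a ketone reduction of unknown facial preference.
- Comparison: this road is clearly shorter, perhaps half the step count, and avoids the late addition to a hindered ketone. The chosen plan offers steps with close precedent, stereocontrol that traces back to one carbinol, and no base-labile tertiary aldol.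

**Alternative 2:** The cut is C4–C5 and O–C6. The aldoxime 3-(1,5-dimethylcyclohepta-2,5-dien-1-yl)propanal oxime A5 is oxidised by NaOCl to 3-(1,5-dimethylcyclohepta-2,5-dien-1-yl)propanenitrile oxide A6. Intramolecular cycloaddition of A6 across C5=C6 closes ring A and gives the ring A-fused isoxazoline A7. Hydrogenolysis of A7 over Raney Ni would unmask the hydroxy ketone 6α-hydroxy-11,12,13-trinor-5-epi-dauc-8-en-4-one A8.
- Merits: intramolecular nitrile oxide cycloadditions are dependable. The tether in A6 admits only the C5=C6 alkene and fixes the C6 oxygen of A7 relative to C1 by geometry, not by a conformational preference. No Lewis acid is involved and the β-hydroxy ketone stays masked in A7.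
- Weak points:
  - The quaternary stereocentre must exist, enantiomerically pure, before the key step, so the hardest problem moves into the synthesis of A5.
  - Suprafacial addition gives the cis ring fusion in A7, so all material must pass through C5 epimerisation at the stage of A8, which can dehydrate.
- Comparison: this road is better in chemoselectivity of ring closure and in how firmly C6 is tied to C1. The chosen plan makes the quaternary carbon in the ring-closing step from an achiral enone, reaches its precursor in five steps, and needs the C5 epimerisation only as a correction.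

**Alternative 3:** The cut is C1–C5, made by migration. The cis-fused decalin mesylate 8a-hydroxy-4a,7-dimethyl-2-(propan-2-yl)-2-(triethylsilyloxy)-1,2,3,4,4a,5,8,8a-octahydronaphthalen-1-yl methanesulfonate A9 is treated with KOtBu or Et2AlCl. C1 shifts from C6 to C5 as the mesylate leaves, one six-membered ring contracts to ring A and the other expands to ring B, giving 4-(triethylsilyloxy)dauc-8-en-6-one A10.
- Merits: the shift is stereospecific, with retention at C1 and inversion at C5. It fixes the trans ring fusion without protonation or equilibration and carries the isopropyl carbinol in from the start. In both respects it is better than the chosen plan.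
- Weak points:
  - A9 needs four contiguous stereocentres with methyl, hydroxyl, mesylate and silyloxy all on one face, and the equatorial mesylate anti to the ring-fusion bond. This is a long prelude.
  - The C6 ketone of A10 keeps C5 epimerisable and must be reduced to the α-alcohol.
  - The protecting-group traffic between the C4 and C6 oxygens is no shorter than in the chosen endgame.
- Comparison: the chosen plan has a five-step precursor, a single asymmetric reaction, and the C6 oxygen at the correct oxidation level and configuration from the outset.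

Key step: step 6

Remark: 2-bromo-3-methylcyclopent-2-en-1-one and the chiral oxazoline–sulfonamide ligand are taken as purchasable. The ligand enantiomer is assumed to be chosen so that the carbinol formed in step 4 is S.

## Route

Step 1
Reactants: 1 but-2-yn-1-ol
Product: 2 (2Z)-3-(triethylsilyl)but-2-en-1-ol
Conditions: Et3SiH (1.2 equiv), [Cp*Ru(MeCN)3]PF6 (1 mol %), CH2Cl2, 0 °C to rt
Reagents that add atoms: triethylsilane CC[SiH](CC)CC
Why: Ruthenium-catalysed trans-hydrosilylation of a propargylic alcohol; silicon goes to the alkyne carbon remote from the hydroxyl and H and Si add anti, which gives the Z vinylsilane; a minor regioisomer would be removed by chromatography.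

Step 2
Reactants: 2 (2Z)-3-(triethylsilyl)but-2-en-1-ol; 3 triethyl orthoacetate
Product: 5 ethyl 3-methyl-3-(triethylsilyl)pent-4-enoate (racemic), via mixed ketene acetal 4 (not isolated)
Conditions: MeC(OEt)3 (6 equiv), EtCO2H (0.1 equiv), 140 °C, EtOH distilled off
Reagents that add atoms: none
Why: Johnson–Claisen rearrangement; acid-catalysed exchange gives ketene acetal 4, whose [3,3] shift forms C7–C8 at the silyl-bearing carbon, as in the rearrangement of 3,3-disubstituted allylic alcohols to 3,3-disubstituted pent-4-enoates; the new quaternary carbon is racemic, which is harmless because it becomes sp2 in step 6.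

Step 3
Reactants: 5 ethyl 3-methyl-3-(triethylsilyl)pent-4-enoate
Product: 6 3-methyl-3-(triethylsilyl)pent-4-enal (racemic)
Conditions: i-Bu2AlH (1.1 equiv), CH2Cl2, −78 °C; MeOH, then aq. potassium sodium tartrate
Reagents that add atoms: none
Why: Partial reduction of an ester with i-Bu2AlH; the tetrahedral aluminium hemiacetal persists at −78 °C until the quench, and the β-quaternary carbon slows over-reduction.

Step 4
Reactants: 6 3-methyl-3-(triethylsilyl)pent-4-enal; 7 2-bromo-3-methylcyclopent-2-en-1-one
Product: 8 2-[(1S)-1-hydroxy-3-methyl-3-(triethylsilyl)pent-4-en-1-yl]-3-methylcyclopent-2-en-1-one (both epimers at the silyl carbon)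
Conditions: CrCl2 (10 mol %), chiral oxazoline–sulfonamide ligand (11 mol %), proton sponge (11 mol %), NiCl2(dmp) (2 mol %, dmp = 2,9-dimethyl-1,10-phenanthroline), Mn (2 equiv), Cp2ZrCl2 (1.2 equiv), LiCl (2 equiv), MeCN, rt
Reagents that add atoms: none
Why: Catalytic asymmetric Nozaki–Hiyama–Kishi coupling; zerovalent nickel inserts into the electron-poor C–Br bond, transmetalation gives an alkenylchromium species that adds to the aldehyde and not to the enone carbonyl, and the chiral ligand on chromium sets C6 (S); the remote racemic silyl carbon gives two epimers that are carried on together.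

Step 5
Reactants: 8 2-[(1S)-1-hydroxy-3-methyl-3-(triethylsilyl)pent-4-en-1-yl]-3-methylcyclopent-2-en-1-one
Product: 9 2-[(1S)-1-(tert-butyldimethylsilyloxy)-3-methyl-3-(triethylsilyl)pent-4-en-1-yl]-3-methylcyclopent-2-en-1-one (both epimers at the silyl carbon)
Conditions: TBSCl (1.5 equiv), imidazole (3 equiv), DMF, rt
Reagents that add atoms: tert-butyldimethylsilyl chloride CC(C)(C)[Si](C)(C)Cl
Why: Standard silylation of a secondary allylic alcohol; the bulky, non-chelating silyl ether is the control element of step 6 and stays on C6 until the ester is in place.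

Step 6
Reactants: 9 2-[(1S)-1-(tert-butyldimethylsilyloxy)-3-methyl-3-(triethylsilyl)pent-4-en-1-yl]-3-methylcyclopent-2-en-1-one
Product: 11 (1R,5S,6S)-6-(tert-butyldimethylsilyloxy)-11,12,13-trinordauc-8-en-4-one, via aluminium enolate 10 (not isolated)
Conditions: EtAlCl2 (1.5 equiv), toluene, −78 to −20 °C; sat. aq. NaHCO3; then DBU (0.1 equiv), toluene, rt if C5 epimers are present
Reagents that add atoms: none
Why: EtAlCl2 binds the C4 carbonyl oxygen and turns the enone into an oxyallyl cation whose tertiary terminus C1 is attacked by C10, the alkene carbon remote from silicon; the β-silyl cation at C9 then loses the triethylsilyl group to chloride, so the alkene appears at C8=C9 and enolate 10 remains until work-up. This is an intramolecular Hosomi–Sakurai conjugate addition, the closest known type being the EtAlCl2-promoted cyclisation of allylsilane-tethered cycloalkenones, which also closes seven-membered rings and forms quaternary carbons. Ring B closes in a 7-endo-trig mode with respect to the enone, because the tether is anchored on the α-carbon C5. C1 (R) is controlled by C6: allylic 1,3-strain with the C1 methyl group keeps H6 and not the silyloxy group beside that methyl, and in this rotamer the chain reaches C1 only from the face that leaves the methyl group β; both epimers at the silyl carbon converge because that carbon becomes sp2. C5 (S) is set by protonation of 10 and, where needed, by DBU equilibration; the trans-fused ketone is expected to be the stable epimer because only there are the C4 carbonyl carbon and the bulky C6 silyloxy group trans on ring B. The step needs conjugate addition to win over carbonyl addition, which would also close a seven-membered ring; the π-nucleophile and the Lewis-acid-complexed enone secure this, as in the intermolecular reaction that builds quaternary carbons from β,β-disubstituted enones. It also needs desilylation to outrun collapse to a cyclobutane or a silyl-retaining cyclopentane, which the chloride-labile triethylsilyl group and the low temperature favour.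

Step 7
Reactants: 11 (1R,5S,6S)-6-(tert-butyldimethylsilyloxy)-11,12,13-trinordauc-8-en-4-one
Product: 12 (1R,4R,5S,6S)-6-(tert-butyldimethylsilyloxy)dauc-8-en-4-ol
Conditions: CeCl3 (2 equiv), i-PrMgCl (2 equiv), THF, −78 °C, then 11, −78 to 0 °C; aq. NH4Cl
Reagents that add atoms: isopropylmagnesium chloride CC(C)[Mg]Cl
Why: Organocerium addition to a hindered, enolisable ketone; the weakly basic i-PrCeCl2 suppresses enolisation (and with it loss of the C6 silyloxy group) and β-hydride reduction; attack on the α face, anti to the β-oriented C1 methyl group and C5–C6 bond, places isopropyl α and hydroxyl β (4R).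

Step 8
Reactants: 13 vanillic acid
Product: 15 3-methoxy-4-(prop-2-enyloxy)benzoic acid, via allyl ester 14 (not isolated)
Conditions: allyl bromide (2.5 equiv), K2CO3 (3 equiv), DMF, 60 °C; then 2 M aq. NaOH, MeOH, 60 °C; HCl to pH 2
Reagents that add atoms: allyl bromide C=CCBr; sodium hydroxide [Na+].[OH-]
Why: Williamson allylation of phenoxide and carboxylate followed by saponification of the allyl ester in the same flask; the aryl allyl ether is inert to hydroxide.

Step 9
Reactants: 15 3-methoxy-4-(prop-2-enyloxy)benzoic acid
Product: 16 3-methoxy-4-(prop-2-enyloxy)benzoyl chloride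
Conditions: (COCl)2 (1.5 equiv), DMF (cat.), CH2Cl2, 0 °C to rt; evaporate, use crude
Reagents that add atoms: oxalyl chloride O=C(Cl)C(=O)Cl
Why: Acid chloride formation through the chloroiminium species from DMF and oxalyl chloride; the allyl ether and the methoxy group are untouched.

Step 10
Reactants: 12 (1R,4R,5S,6S)-6-(tert-butyldimethylsilyloxy)dauc-8-en-4-ol; 16 3-methoxy-4-(prop-2-enyloxy)benzoyl chloride
Product: 18 (1R,4R,5S,6S)-6-(tert-butyldimethylsilyloxy)dauc-8-en-4-yl 3-methoxy-4-(prop-2-enyloxy)benzoate, via lithium alkoxide 17 (not isolated)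
Conditions: n-BuLi (1.05 equiv), THF, −78 °C; then 16 (1.5 equiv), −78 °C to rt
Reagents that add atoms: none
Why: Acylation of a lithium tert-alkoxide by an aroyl chloride, the reaction type used to make tert-butyl esters; prior deprotonation makes the hindered C4 oxygen the only nucleophile, and the lithium counter-ion at low temperature disfavours transfer of the silyl group from O6.

Step 11
Reactants: 18 (1R,4R,5S,6S)-6-(tert-butyldimethylsilyloxy)dauc-8-en-4-yl 3-methoxy-4-(prop-2-enyloxy)benzoate
Product: 19 (1R,4R,5S,6S)-6-hydroxydauc-8-en-4-yl 3-methoxy-4-(prop-2-enyloxy)benzoate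
Conditions: HF·pyridine, pyridine/THF, 0 °C to rt
Reagents that add atoms: none
Why: Fluoride cleavage of a secondary silyl ether under non-basic conditions, so no alkoxide forms at C6 and the C4 ester cannot migrate; ester, allyl ether and alkene are inert to the reagent.

Step 12
Reactants: 19 (1R,4R,5S,6S)-6-hydroxydauc-8-en-4-yl 3-methoxy-4-(prop-2-enyloxy)benzoate
Product: 20 (1R,4R,5S,6S,8R,9S)-8,9-epoxy-6-hydroxydaucan-4-yl 3-methoxy-4-(prop-2-enyloxy)benzoate
Conditions: VO(acac)2 (5 mol %), t-BuOOH (1.5 equiv, in decane), CH2Cl2, 0 °C to rt
Reagents that add atoms: tert-butyl hydroperoxide CC(C)(C)OO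
Why: Hydroxyl-directed epoxidation of a homoallylic alcohol; the vanadate ester of the 6α-hydroxyl delivers oxygen to the α face of C8=C9 (8R,9S), which is also the face away from the C1 methyl group, and the undirected allyl ether alkene does not react.

Step 13
Reactants: 20 (1R,4R,5S,6S,8R,9S)-8,9-epoxy-6-hydroxydaucan-4-yl 3-methoxy-4-(prop-2-enyloxy)benzoate
Product: 21 (1R,4R,5S,6S,8R,9S)-8,9-epoxy-6-hydroxydaucan-4-yl 4-hydroxy-3-methoxybenzoate
Conditions: Pd(PPh3)4 (5 mol %), morpholine (5 equiv), THF, rt
Reagents that add atoms: none
Why: Tsuji–Trost-type deallylation of an aryl allyl ether; zerovalent palladium ionises the allyl ether with phenoxide as leaving group and morpholine captures the allyl unit; the neutral conditions leave the epoxide, the tertiary ester and the free C6 hydroxyl untouched.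

## Compound list

1 | but-2-yn-1-ol | CC#CCO | starting material
2 | (2Z)-3-(triethylsilyl)but-2-en-1-ol | C/C(=C/CO)[Si](CC)(CC)CC | intermediate
3 | triethyl orthoacetate (1,1,1-triethoxyethane) | CCOC(C)(OCC)OCC | starting material
4 | 1-ethoxy-1-{[(2Z)-3-(triethylsilyl)but-2-en-1-yl]oxy}ethene (mixed ketene acetal) | C=C(OCC)OC/C=C(/C)[Si](CC)(CC)CC | intermediate (not isolated)
5 | ethyl 3-methyl-3-(triethylsilyl)pent-4-enoate (racemic) | CCOC(=O)CC(C)(C=C)[Si](CC)(CC)CC | intermediate
6 | 3-methyl-3-(triethylsilyl)pent-4-enal (racemic) | O=CCC(C)(C=C)[Si](CC)(CC)CC | intermediate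
7 | 2-bromo-3-methylcyclopent-2-en-1-one | CC1=C(Br)C(=O)CC1 | starting material
8 | 2-[(1S)-1-hydroxy-3-methyl-3-(triethylsilyl)pent-4-en-1-yl]-3-methylcyclopent-2-en-1-one (both epimers at the silyl carbon) | CC1=C([C@@H](O)CC(C)([Si](CC)(CC)CC)C=C)C(=O)CC1 | intermediate
9 | 2-[(1S)-1-(tert-butyldimethylsilyloxy)-3-methyl-3-(triethylsilyl)pent-4-en-1-yl]-3-methylcyclopent-2-en-1-one (both epimers at the silyl carbon) | CC1=C([C@@H](O[Si](C)(C)C(C)(C)C)CC(C)([Si](CC)(CC)CC)C=C)C(=O)CC1 | intermediate
10 | chloro(ethyl)aluminium C4 enolate of 11 (C4=C5, O–Al) | CC[Al](Cl)OC=2CC[C@]3(C)CC=C(C)C[C@H](O[Si](C)(C)C(C)(C)C)C3=2 | intermediate (not isolated)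
11 | (1R,5S,6S)-6-(tert-butyldimethylsilyloxy)-11,12,13-trinordauc-8-en-4-one, i.e. (3aR,8S,8aS)-8-(tert-butyldimethylsilyloxy)-3a,6-dimethyl-3,3a,4,7,8,8a-hexahydroazulen-1(2H)-one; trans-fused, methyl β, H5 α, silyloxy α | O=C2CC[C@]3(C)CC=C(C)C[C@H](O[Si](C)(C)C(C)(C)C)[C@H]32 | intermediate
12 | (1R,4R,5S,6S)-6-(tert-butyldimethylsilyloxy)dauc-8-en-4-ol (4β-hydroxyl, 4α-isopropyl) | O[C@@]2(C(C)C)CC[C@]3(C)CC=C(C)C[C@H](O[Si](C)(C)C(C)(C)C)[C@H]32 | intermediate
13 | vanillic acid (4-hydroxy-3-methoxybenzoic acid) | COc1cc(C(=O)O)ccc1O | starting material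
14 | prop-2-enyl 3-methoxy-4-(prop-2-enyloxy)benzoate | COc1cc(C(=O)OCC=C)ccc1OCC=C | intermediate (not isolated)
15 | 3-methoxy-4-(prop-2-enyloxy)benzoic acid | COc1cc(C(=O)O)ccc1OCC=C | intermediate
16 | 3-methoxy-4-(prop-2-enyloxy)benzoyl chloride | COc1cc(C(=O)Cl)ccc1OCC=C | intermediate
17 | lithium (1R,4R,5S,6S)-6-(tert-butyldimethylsilyloxy)dauc-8-en-4-olate | [Li]O[C@@]2(C(C)C)CC[C@]3(C)CC=C(C)C[C@H](O[Si](C)(C)C(C)(C)C)[C@H]32 | intermediate (not isolated)
18 | (1R,4R,5S,6S)-6-(tert-butyldimethylsilyloxy)dauc-8-en-4-yl 3-methoxy-4-(prop-2-enyloxy)benzoate | COc1cc(C(=O)O[C@@]2(C(C)C)CC[C@]3(C)CC=C(C)C[C@H](O[Si](C)(C)C(C)(C)C)[C@H]32)ccc1OCC=C | intermediate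
19 | (1R,4R,5S,6S)-6-hydroxydauc-8-en-4-yl 3-methoxy-4-(prop-2-enyloxy)benzoate | COc1cc(C(=O)O[C@@]2(C(C)C)CC[C@]3(C)CC=C(C)C[C@H](O)[C@H]32)ccc1OCC=C | intermediate
20 | (1R,4R,5S,6S,8R,9S)-8,9-epoxy-6-hydroxydaucan-4-yl 3-methoxy-4-(prop-2-enyloxy)benzoate (α-epoxide) | COc1cc(C(=O)O[C@@]2(C(C)C)CC[C@]3(C)C[C@@H]4O[C@]4(C)C[C@H](O)[C@H]32)ccc1OCC=C | intermediate
21 | (1R,4R,5S,6S,8R,9S)-8,9-epoxy-6-hydroxydaucan-4-yl 4-hydroxy-3-methoxybenzoate (CNP0315707.1) | COc1cc(C(=O)O[C@@]2(C(C)C)CC[C@]3(C)C[C@@H]4O[C@]4(C)C[C@H](O)[C@H]32)ccc1O | target

## Step count and least certain steps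

Total: 13 steps. Longest linear sequence: 11 steps (steps 1–7 and 10–13, from but-2-yn-1-ol); steps 8 and 9 prepare the acyl fragment.

**Step 6 (key step).** Several processes could divert it:
- protodesilylation of the tertiary allylsilane before the C–C bond forms;
- attack of C10 on the carbonyl carbon instead of C1;
- collapse of the β-silyl cation onto the enolate instead of desilylation;
- unequal reactivity of the two epimers at the silyl carbon;
- protonation of the enolate on the β face, followed by loss of the C6 silyloxy group during base equilibration.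

The C5 question is the least secure part, since the preference for the trans-fused ketone rests on a structural argument only.

Fallback: ring B is closed at C8=C9 by metathesis, and C1–C10 is made beforehand by a 1,2-allylation/anionic oxy-Cope sequence, which is the standard answer to hindered enones. It sets out from 7 and returns at 11.
- Dess–Martin oxidation of 3-methylbut-3-en-1-ol gives 3-methylbut-3-enal F1, used at once.
- The coupling of step 4 with this aldehyde gives 2-[(1S)-1-hydroxy-3-methylbut-3-en-1-yl]-3-methylcyclopent-2-en-1-one F2.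
- Silylation as in step 5 gives 2-[(1S)-1-(tert-butyldimethylsilyloxy)-3-methylbut-3-en-1-yl]-3-methylcyclopent-2-en-1-one F3.
- Allylmagnesium bromide in THF at −78 °C adds to the carbonyl group on the face away from the silyloxy group and gives (1R)-2-[(1S)-1-(tert-butyldimethylsilyloxy)-3-methylbut-3-en-1-yl]-3-methyl-1-(prop-2-en-1-yl)cyclopent-2-en-1-ol F4; the C4 epimer would be separated here.
- KH and 18-crown-6 in THF trigger the [3,3] shift that carries the allyl group suprafacially from C4 to C1. Cold protonation gives (2S,3R)-2-[(1S)-1-(tert-butyldimethylsilyloxy)-3-methylbut-3-en-1-yl]-3-methyl-3-(prop-2-en-1-yl)cyclopentan-1-one F5.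
- Ring-closing metathesis with the second-generation Grubbs catalyst, RuCl2(H2IMes)(PCy3)(=CHPh), in CH2Cl2 at 40 °C then forms the trisubstituted C8=C9 alkene and gives 11.

**Step 4.** Oxidative addition to the alkenyl bromide may be slow, reductive debromination may compete, and the ligand may induce poorly with a β-quaternary aldehyde.

Fallback: the α-ketovinyl anion route with a reagent-controlled reduction. It sets out from 7 and returns at 8.
- Ketalisation (ethylene glycol, TsOH, benzene, water removed) gives 6-bromo-7-methyl-1,4-dioxaspiro[4.4]non-6-ene F6.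
- Bromine–lithium exchange with n-BuLi at −78 °C and addition to 6 gives 3-methyl-1-(7-methyl-1,4-dioxaspiro[4.4]non-6-en-6-yl)-3-(triethylsilyl)pent-4-en-1-ol F7 as a stereoisomer mixture.
- Dess–Martin oxidation gives 3-methyl-1-(7-methyl-1,4-dioxaspiro[4.4]non-6-en-6-yl)-3-(triethylsilyl)pent-4-en-1-one F8.
- Corey–Bakshi–Shibata reduction (oxazaborolidine enantiomer chosen for the S alcohol, BH3·SMe2) gives (1S)-3-methyl-1-(7-methyl-1,4-dioxaspiro[4.4]non-6-en-6-yl)-3-(triethylsilyl)pent-4-en-1-ol F9.
- PPTS in wet acetone releases the enone and gives 8.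

**Step 10.** The alkoxide may be too hindered to be acylated, or the silyl group may move from O6 to the C4 alkoxide, after which acylation would take place at C6.

Fallback: exchange the C6 protecting group for one that cannot migrate. It sets out from 12 and returns at 19.
- n-Bu4NF in THF gives (1R,4R,5S,6S)-dauc-8-ene-4,6-diol F10.
- NaH, 4-methoxybenzyl chloride and n-Bu4NI in DMF etherify only the secondary hydroxyl and give (1R,4R,5S,6S)-6-(4-methoxybenzyloxy)dauc-8-en-4-ol F11.
- KN(SiMe3)2 and then 16 give (1R,4R,5S,6S)-6-(4-methoxybenzyloxy)dauc-8-en-4-yl 3-methoxy-4-(prop-2-enyloxy)benzoate F12.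
- DDQ in buffered wet CH2Cl2 removes the benzyl ether and gives 19.

**Step 7.** Enolisation with loss of the C6 silyloxy group, reduction by β-hydride transfer from the isopropyl reagent, or insufficient facial selectivity could intervene.

Fallback: a smaller sp2 nucleophile without a transferable β-hydride. It sets out from 11 and returns at 12. Isopropenylmagnesium bromide with CeCl3 in THF gives (1R,4S,5S,6S)-6-(tert-butyldimethylsilyloxy)dauca-8,11-dien-4-ol F13 (4β-hydroxyl). Hydrogenation with RhCl(PPh3)3 in benzene under H2 (1 atm) saturates the 1,1-disubstituted alkene in preference to the trisubstituted ring alkene and gives 12.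

## Further compounds

F1 | step 6 | 3-methylbut-3-enal | CC(=C)CC=O
F2 | step 6 | 2-[(1S)-1-hydroxy-3-methylbut-3-en-1-yl]-3-methylcyclopent-2-en-1-one | CC1=C([C@@H](O)CC(C)=C)C(=O)CC1
F3 | step 6 | 2-[(1S)-1-(tert-butyldimethylsilyloxy)-3-methylbut-3-en-1-yl]-3-methylcyclopent-2-en-1-one | CC1=C([C@@H](O[Si](C)(C)C(C)(C)C)CC(C)=C)C(=O)CC1
F4 | step 6 | (1R)-2-[(1S)-1-(tert-butyldimethylsilyloxy)-3-methylbut-3-en-1-yl]-3-methyl-1-(prop-2-en-1-yl)cyclopent-2-en-1-ol | C=CC[C@]1(O)CCC(C)=C1[C@@H](O[Si](C)(C)C(C)(C)C)CC(C)=C
F5 | step 6 | (2S,3R)-2-[(1S)-1-(tert-butyldimethylsilyloxy)-3-methylbut-3-en-1-yl]-3-methyl-3-(prop-2-en-1-yl)cyclopentan-1-one | O=C1CC[C@](C)(CC=C)[C@H]1[C@@H](O[Si](C)(C)C(C)(C)C)CC(C)=C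
F6 | step 4 | 6-bromo-7-methyl-1,4-dioxaspiro[4.4]non-6-ene | CC1=C(Br)C2(CC1)OCCO2
F7 | step 4 | 3-methyl-1-(7-methyl-1,4-dioxaspiro[4.4]non-6-en-6-yl)-3-(triethylsilyl)pent-4-en-1-ol (stereoisomer mixture) | CC1=C(C(O)CC(C)([Si](CC)(CC)CC)C=C)C2(CC1)OCCO2
F8 | step 4 | 3-methyl-1-(7-methyl-1,4-dioxaspiro[4.4]non-6-en-6-yl)-3-(triethylsilyl)pent-4-en-1-one | CC1=C(C(=O)CC(C)([Si](CC)(CC)CC)C=C)C2(CC1)OCCO2
F9 | step 4 | (1S)-3-methyl-1-(7-methyl-1,4-dioxaspiro[4.4]non-6-en-6-yl)-3-(triethylsilyl)pent-4-en-1-ol (both epimers at the silyl carbon) | CC1=C([C@@H](O)CC(C)([Si](CC)(CC)CC)C=C)C2(CC1)OCCO2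
F10 | step 10 | (1R,4R,5S,6S)-dauc-8-ene-4,6-diol | O[C@@]2(C(C)C)CC[C@]3(C)CC=C(C)C[C@H](O)[C@H]32
F11 | step 10 | (1R,4R,5S,6S)-6-(4-methoxybenzyloxy)dauc-8-en-4-ol | O[C@@]2(C(C)C)CC[C@]3(C)CC=C(C)C[C@H](OCc4ccc(OC)cc4)[C@H]32
F12 | step 10 | (1R,4R,5S,6S)-6-(4-methoxybenzyloxy)dauc-8-en-4-yl 3-methoxy-4-(prop-2-enyloxy)benzoate | COc1cc(C(=O)O[C@@]2(C(C)C)CC[C@]3(C)CC=C(C)C[C@H](OCc4ccc(OC)cc4)[C@H]32)ccc1OCC=C
F13 | step 7 | (1R,4S,5S,6S)-6-(tert-butyldimethylsilyloxy)dauca-8,11-dien-4-ol | O[C@@]2(C(C)=C)CC[C@]3(C)CC=C(C)C[C@H](O[Si](C)(C)C(C)(C)C)[C@H]32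
A1 | alternative 1 | 3,6-dimethylcyclohepta-2,5-dien-1-one | CC1=CC(=O)CC(C)=CC1
A2 | alternative 1 | 1-(propan-2-yl)cyclopropan-1-ol | CC(C)C1(O)CC1
A3 | alternative 1 | ethyl(4-methyl-3-oxopentyl)zinc | CC[Zn]CCC(=O)C(C)C
A4 | alternative 1 | 4-hydroxydauc-8-en-6-one (C1, C4, C5 as in the target) | O[C@@]2(C(C)C)CC[C@]3(C)CC=C(C)CC(=O)[C@H]32
A5 | alternative 2 | 3-(1,5-dimethylcyclohepta-2,5-dien-1-yl)propanal oxime (quaternary carbon as C1 of the target) | ON=CCC[C@@]1(C)C=CCC(C)=CC1
A6 | alternative 2 | 3-(1,5-dimethylcyclohepta-2,5-dien-1-yl)propanenitrile oxide (quaternary carbon as C1 of the target) | [O-][N+]#CCC[C@@]1(C)C=CCC(C)=CC1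
A7 | alternative 2 | ring A-fused isoxazoline, C4=N–O–C6 (C1 and C6 as in the target, C5 epimeric) | C1(=NO[C@H]2CC(C)=CC[C@@]3(C)CC1)[C@@H]23
A8 | alternative 2 | 6α-hydroxy-11,12,13-trinor-5-epi-dauc-8-en-4-one | O=C2CC[C@]3(C)CC=C(C)C[C@H](O)[C@@H]32
A9 | alternative 3 | cis-fused 8a-hydroxy-4a,7-dimethyl-2-(propan-2-yl)-2-(triethylsilyloxy)-1,2,3,4,4a,5,8,8a-octahydronaphthalen-1-yl methanesulfonate | CC[Si](CC)(CC)O[C@@]2(C(C)C)CC[C@]3(C)CC=C(C)C[C@]3(O)[C@H]2OS(C)(=O)=O
A10 | alternative 3 | 4-(triethylsilyloxy)dauc-8-en-6-one (C1, C4, C5 as in the target) | CC[Si](CC)(CC)O[C@@]2(C(C)C)CC[C@]3(C)CC=C(C)CC(=O)[C@H]32
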